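**Retrosynthetic overview**

- The route rests on the two benzylic CH stereocentres on C3 and C5 of the hexanoyl-trihydroxybenzene ring. Each is flanked by two phenolic OH groups and bonded to the enolic C2 of a 2-hydroxy-3,3,5,5-tetramethyl-4,6-dioxocyclohexene (syncarpyl) ring, so each is the adduct of syncarpic acid C2 to an ortho-quinone methide of the core.
- Both CH–C2(syncarpyl) bonds are cut together, giving a stereorandom bis(1-tosylalkyl) hexanoylphloroglucinol and two syncarpic acid units. In the forward sense, base-triggered sulfinate loss and squaramide-controlled conjugate addition form them arm by arm in one flask.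
- The bis-sulfone comes from hexanoylphloroglucinol by two successive aldehyde/sulfinate condensations (isobutyraldehyde, then isovaleraldehyde). Hexanoylphloroglucinol comes from phloroglucinol and hexanoyl chloride.
- Syncarpic acid is made from 2,4,6-trihydroxyacetophenone by dearomatising tetra-C-methylation and retro-Claisen deacetylation.
- Ring order: no ring is closed anywhere. The benzene core is bought, and the two trione rings arise by dearomatisation of a second bought benzene ring.

Key step: step 6

Assumption: whichever pseudo-enantiomer of the squaramide delivers the R configuration at both arms is used, and the intermediates of the key step are drawn with the isopropyl-bearing arm reacting first; the opposite order converges on the same product.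

**Route**

Step 1
Reactants: 1 phloroglucinol; 2 hexanoyl chloride
Product: 3 1-(2,4,6-trihydroxyphenyl)hexan-1-one (hexanoylphloroglucinol)
Conditions: AlCl3 (3.5 equiv), PhNO2–CH2Cl2, 0 → 45 °C; then ice/2 M HCl
Reagents that add atoms: none
Why: Friedel–Crafts C-acylation of the very electron-rich ring (directly or by O-acylation and Fries shift) should stop after one acyl group, because the aryl ketone chelated to aluminium deactivates the ring and the acid chloride is limiting.

Step 2
Reactants: 3 1-(2,4,6-trihydroxyphenyl)hexan-1-one; 4 isobutyraldehyde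
Product: 6 1-[2,4,6-trihydroxy-3-(2-methyl-1-tosylpropyl)phenyl]hexan-1-one (racemic), via o-quinone methide 5 (not isolated)
Conditions: 3 (1.3 equiv), 4 (1.0 equiv, slow addition), p-TolSO2Na (2.5 equiv), HCO2H–H2O (1:1), rt
Reagents that add atoms: sodium p-toluenesulfinate, Cc1ccc(cc1)S(=O)[O-].[Na+]
Why: In this three-component Mannich-type sulfonylalkylation, acid-promoted hydroxyalkylation of a free ring position and dehydration give quinone methide 5, which excess sulfinate should capture at sulfur to give the sparingly soluble sulfone, while the limiting aldehyde and the deactivating sulfonylalkyl group hold back the second ring position; the new centre is racemic, which is irrelevant.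

Step 3
Reactants: 6 1-[2,4,6-trihydroxy-3-(2-methyl-1-tosylpropyl)phenyl]hexan-1-one; 7 isovaleraldehyde (3-methylbutanal)
Product: 9 1-[2,4,6-trihydroxy-3-(3-methyl-1-tosylbutyl)-5-(2-methyl-1-tosylpropyl)phenyl]hexan-1-one (mixture of all stereoisomers), via o-quinone methide 8 (not isolated)
Conditions: 7 (2 equiv), p-TolSO2Na (3 equiv), HCO2H–H2O (2:1), rt → 35 °C
Reagents that add atoms: sodium p-toluenesulfinate, Cc1ccc(cc1)S(=O)[O-].[Na+]
Why: The same Mannich-type sulfonylalkylation at the last free ring position should proceed with the α-unbranched aldehyde in excess, the first sulfone arm being able to ionise only reversibly in the sulfinate-rich medium; the second centre forms without control and both centres are erased in step 6.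

Step 4
Reactants: 10 2,4,6-trihydroxyacetophenone (phloroacetophenone)
Product: 11 2-acetyl-3-hydroxy-4,4,6,6-tetramethylcyclohex-2-ene-1,5-dione (acetylsyncarpic acid)
Conditions: NaOMe (5 equiv), MeI (6 equiv), MeOH, 0 °C → reflux; then aq. HCl
Reagents that add atoms: iodomethane, CI
Why: Exhaustive dearomatising C-methylation of the phloroglucinol polyanion should place two methyl groups on each of the two unsubstituted ring carbons (the soft enolate carbons), the acetyl group blocking the third; this is the long-established entry to acylsyncarpic acids.

Step 5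
Reactants: 11 2-acetyl-3-hydroxy-4,4,6,6-tetramethylcyclohex-2-ene-1,5-dione
Product: 12 syncarpic acid (2,2,4,4-tetramethylcyclohexane-1,3,5-trione)
Conditions: 6 M aq. HCl, reflux
Reagents that add atoms: none
Why: Acid-mediated retro-Claisen deacylation of the 2-acyl-1,3-dione should remove the exocyclic acetyl group as acetic acid, the ring carbonyls being shielded by the flanking quaternary carbons.

Step 6
Reactants: 9 1-[2,4,6-trihydroxy-3-(3-methyl-1-tosylbutyl)-5-(2-methyl-1-tosylpropyl)phenyl]hexan-1-one; 12 syncarpic acid (two equivalents incorporated)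
Product: 16 target (R at both benzylic carbons), via first quinone methide 13 (not isolated), via mono-adduct sulfone 14 (not isolated), via second quinone methide 15 (not isolated)
Conditions: 12 (2.5 equiv), quinine- or quinidine-derived 3,5-bis(trifluoromethyl)phenyl squaramide (20 mol %, one pseudo-enantiomer, selected for (R,R)-16), 5% aq. NaHCO3 (3 equiv), CH2Cl2, Ar, 0 °C → rt; then cold 1 M HCl to pH 3
Reagents that add atoms: none
Why: Hydrogencarbonate (or the quinuclidine of the catalyst) ionises a phenol next to a sulfonylalkyl arm and the phenoxide expels p-toluenesulfinate by 1,4-elimination to the planar quinone methide 13, erasing the configuration of that sulfone carbon; the squaramide N–H pair binds the quinone-methide carbonyl, the protonated quinuclidine carries the syncarpate, and C2 of the syncarpate adds to the exocyclic carbon with rearomatisation to 14, after which the same events at the other arm (via 15) give 16. The closest known reaction type is the squaramide-catalysed enantioselective conjugate addition of cyclic 1,3-dicarbonyl compounds and other acidic carbon nucleophiles to ortho-quinone methides released from 2-(1-sulfonylalkyl)phenols by aqueous hydrogencarbonate. No ring is closed: two C–C bonds are formed and the adducts stay open because the medium is never hot or strongly acidic, so cyclodehydration of enol and phenol to a pyran should not set in. Each of the two new benzylic stereocentres (both R) is controlled by the catalyst, which exposes the same enantioface of each quinone methide whichever sulfone epimer it came from, and because the two additions are independent a residual wrong-face event ends up mainly in the unlike diastereomer, to be removed by chromatography or crystallisation. The step needs enantioface selectivity over the catalyst-free addition of sodium syncarpate, C- over O-alkylation and one alkylation per nucleophile; the oxygens flanking each exocyclic carbon and the hexanoyl chelate offer a defined hydrogen-bond acceptor site for the squaramide, the quinone-methide geometries interconvert by proton shift between the flanking oxygens so that the best-bound one reacts, and C2 of syncarpic acid is a soft, strongly acidic carbon that is fully substituted after one addition.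

**Compound list**

1 | phloroglucinol | Oc1cc(O)cc(O)c1 | starting material
2 | hexanoyl chloride | CCCCCC(Cl)=O | starting material
3 | 1-(2,4,6-trihydroxyphenyl)hexan-1-one | CCCCCC(=O)c1c(O)cc(O)cc1O | intermediate
4 | isobutyraldehyde | CC(C)C=O | starting material
5 | 2-hexanoyl-3,5-dihydroxy-6-(2-methylpropylidene)cyclohexa-2,4-dien-1-one (alkene geometry undefined) | CCCCCC(=O)C1=C(O)C=C(O)C(=CC(C)C)C1=O | intermediate (not isolated)
6 | 1-[2,4,6-trihydroxy-3-(2-methyl-1-tosylpropyl)phenyl]hexan-1-one (racemic) | CCCCCC(=O)c1c(O)cc(O)c(C(C(C)C)S(=O)(=O)c2ccc(C)cc2)c1O | intermediate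
7 | isovaleraldehyde (3-methylbutanal) | CC(C)CC=O | starting material
8 | 2-hexanoyl-3,5-dihydroxy-6-(3-methylbutylidene)-4-(2-methyl-1-tosylpropyl)cyclohexa-2,4-dien-1-one (racemic, alkene geometry undefined) | CCCCCC(=O)C1=C(O)C(C(C(C)C)S(=O)(=O)c2ccc(C)cc2)=C(O)C(=CCC(C)C)C1=O | intermediate (not isolated)
9 | 1-[2,4,6-trihydroxy-3-(3-methyl-1-tosylbutyl)-5-(2-methyl-1-tosylpropyl)phenyl]hexan-1-one (all stereoisomers) | CCCCCC(=O)c1c(O)c(C(CC(C)C)S(=O)(=O)c2ccc(C)cc2)c(O)c(C(C(C)C)S(=O)(=O)c2ccc(C)cc2)c1O | intermediate
10 | 2,4,6-trihydroxyacetophenone | CC(=O)c1c(O)cc(O)cc1O | starting material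
11 | 2-acetyl-3-hydroxy-4,4,6,6-tetramethylcyclohex-2-ene-1,5-dione (acetylsyncarpic acid) | CC(=O)C1=C(O)C(C)(C)C(=O)C(C)(C)C1=O | intermediate
12 | syncarpic acid (2,2,4,4-tetramethylcyclohexane-1,3,5-trione) | CC1(C)C(=O)CC(=O)C(C)(C)C1=O | intermediate
13 | 2-hexanoyl-3,5-dihydroxy-4-(3-methyl-1-tosylbutyl)-6-(2-methylpropylidene)cyclohexa-2,4-dien-1-one (both sulfone epimers, alkene geometry undefined) | CCCCCC(=O)C1=C(O)C(C(CC(C)C)S(=O)(=O)c2ccc(C)cc2)=C(O)C(=CC(C)C)C1=O | intermediate (not isolated)
14 | 1-{2,4,6-trihydroxy-3-[(1R)-1-(2-hydroxy-3,3,5,5-tetramethyl-4,6-dioxocyclohex-1-en-1-yl)-2-methylpropyl]-5-(3-methyl-1-tosylbutyl)phenyl}hexan-1-one (both epimers at the sulfone carbon) | CCCCCC(=O)c1c(O)c(C(CC(C)C)S(=O)(=O)c2ccc(C)cc2)c(O)c([C@H](C2=C(O)C(C)(C)C(=O)C(C)(C)C2=O)C(C)C)c1O | intermediate (not isolated)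
15 | 2-hexanoyl-3,5-dihydroxy-4-[(1R)-1-(2-hydroxy-3,3,5,5-tetramethyl-4,6-dioxocyclohex-1-en-1-yl)-2-methylpropyl]-6-(3-methylbutylidene)cyclohexa-2,4-dien-1-one (alkene geometry undefined) | CCCCCC(=O)C1=C(O)C([C@H](C2=C(O)C(C)(C)C(=O)C(C)(C)C2=O)C(C)C)=C(O)C(=CCC(C)C)C1=O | intermediate (not isolated)
16 | 1-{2,4,6-trihydroxy-3-[(1R)-1-(2-hydroxy-3,3,5,5-tetramethyl-4,6-dioxocyclohex-1-en-1-yl)-3-methylbutyl]-5-[(1R)-1-(2-hydroxy-3,3,5,5-tetramethyl-4,6-dioxocyclohex-1-en-1-yl)-2-methylpropyl]phenyl}hexan-1-one | CCCCCC(=O)c1c(O)c([C@@H](CC(C)C)C2=C(O)C(C)(C)C(=O)C(C)(C)C2=O)c(O)c([C@H](C2=C(O)C(C)(C)C(=O)C(C)(C)C2=O)C(C)C)c1O | target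

**Step count**

Total step count: 6. Longest linear sequence: 4 steps (1 → 2 → 3 → 6); the syncarpic acid branch (steps 4 and 5) joins at step 6.

**Steps most likely to fail**

Step 6. Sodium syncarpate may add to the quinone methides at the aqueous interface without the catalyst, which would erode facial selectivity. The second capture may also be slow, and the alkyl quinone methides may isomerise to ortho-vinylphenols. The fallback sets out from 3 and 12 and comes back at 16; it reverses the polarity of the bond formation. Knoevenagel condensation of 12 with 7 (piperidine, then dilute acid) would give 2,2,4,4-tetramethyl-6-(3-methylbutylidene)cyclohexane-1,3,5-trione F1. Friedel–Crafts-type conjugate addition of 3 to F1, mediated by a chiral BINOL–aluminium Lewis acid that chelates the triketone acceptor, would give the mono-adduct 1-{2,4,6-trihydroxy-3-[(1R)-1-(2-hydroxy-3,3,5,5-tetramethyl-4,6-dioxocyclohex-1-en-1-yl)-3-methylbutyl]phenyl}hexan-1-one F2. Condensation of 12 with 4 would give 2,2,4,4-tetramethyl-6-(2-methylpropylidene)cyclohexane-1,3,5-trione F3, to which F2 would add under the same control to give 16. Stereoisomers that the Lewis acid does not suppress would be separated by preparative chromatography on a chiral stationary phase.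

Step 2. The condensation may run on at both free ring positions, and quinone methide 5 may be captured by a second arene (diarylalkane formation) instead of by sulfinate. The fallback sets out from 3 and comes back at 6. Betti-type aminoalkylation of 3 with 4 and morpholine (EtOH, rt), in which the zwitterionic mono-Mannich base is expected to precipitate and so escape a second reaction, would give 1-{2,4,6-trihydroxy-3-[2-methyl-1-(morpholin-4-yl)propyl]phenyl}hexan-1-one F4. Exchange of the amine for sulfinate (p-TolSO2Na, HCO2H–H2O, through the same quinone methide 5) would then deliver 6.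

Step 3. Substitution at the last, doubly flanked ring position may be slow, and during that time the first sulfone arm may ionise and be lost to cross-alkylation. The fallback sets out from 6 and comes back at 14. The catalytic capture would be run first on the mono-sulfone 6 (1.2 equiv of 12, conditions of step 6) to give the mono-adduct 1-{2,4,6-trihydroxy-3-[(1R)-1-(2-hydroxy-3,3,5,5-tetramethyl-4,6-dioxocyclohex-1-en-1-yl)-2-methylpropyl]phenyl}hexan-1-one F5, whose first arm is now a robust C–C bond. Three-component condensation of F5 with 7 and sodium p-toluenesulfinate (HCO2H–H2O, rt) would give 14, which would be isolated and taken through the second half of step 6 to 16.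

**Further compounds**

F1 | step 6 | 2,2,4,4-tetramethyl-6-(3-methylbutylidene)cyclohexane-1,3,5-trione | CC(C)CC=C1C(=O)C(C)(C)C(=O)C(C)(C)C1=O
F2 | step 6 | 1-{2,4,6-trihydroxy-3-[(1R)-1-(2-hydroxy-3,3,5,5-tetramethyl-4,6-dioxocyclohex-1-en-1-yl)-3-methylbutyl]phenyl}hexan-1-one | CCCCCC(=O)c1c(O)c([C@@H](CC(C)C)C2=C(O)C(C)(C)C(=O)C(C)(C)C2=O)c(O)cc1O
F3 | step 6 | 2,2,4,4-tetramethyl-6-(2-methylpropylidene)cyclohexane-1,3,5-trione | CC(C)C=C1C(=O)C(C)(C)C(=O)C(C)(C)C1=O
F4 | step 2 | 1-{2,4,6-trihydroxy-3-[2-methyl-1-(morpholin-4-yl)propyl]phenyl}hexan-1-one (racemic) | CCCCCC(=O)c1c(O)cc(O)c(C(C(C)C)N2CCOCC2)c1O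
F5 | step 3 | 1-{2,4,6-trihydroxy-3-[(1R)-1-(2-hydroxy-3,3,5,5-tetramethyl-4,6-dioxocyclohex-1-en-1-yl)-2-methylpropyl]phenyl}hexan-1-one | CCCCCC(=O)c1c(O)cc(O)c([C@H](C2=C(O)C(C)(C)C(=O)C(C)(C)C2=O)C(C)C)c1O
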